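**Plan**

1. Retrosynthesis: cut (a) the three aryl–O MOM bonds, (b) the C3–C1' bond between ring C and ring B (Suzuki–Miyaura of 3-iodochromone 10 with boronate 16), (c) the C2–C3 bond of ring D, which leads back to the isomeric ortho-ethynylaryl isopropyl ether 14, (d) in fragment A the O1–C2 bond of ring C (enaminone iodocyclisation) and the aryl–CH2 bond of the C6 chain (Sonogashira, then hydrogenation).
2. Enabling feature: on ring B the pyran oxygen O1 (on C8a) and C4 (on C4a) are ortho, C2 is a quaternary OCMe2 carbon, and the C7 oxygen is para to C4a. C2 can therefore begin as the methine carbon of an ordinary isopropyl ether whose C–H lies 1,5 to the ring-bound carbon of an ortho ethynyl group, and the ortho and para oxygens make that carbon a hydride acceptor once a π-acid binds the alkyne.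
3. Forward, fragment A: the acetophenone is iodinated next to its free hydroxyl, the chain is attached and saturated, and a benzyl-to-MOM switch leaves free only the hydroxyl flanked by the ring C–H, so ring C can close only with the chain at C6 and not at C8.
4. Forward, fragment B: aldehyde to terminal alkyne, then a gold-catalysed hydride shift/cyclisation builds ring D from the isopropyl ether without adding an atom; borylation, Suzuki union and MOM removal complete the target.
5. Stereochemistry: the target has no stereocentre; its one ring alkene is cis by ring constraint.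

Key step: step 11

Remark: ring letters are A (benzo ring of the chromone), C (pyranone), B (3-aryl ring) and D (dimethylpyran, numbered as in 2H-chromene). 5-Bromo-2,4-dihydroxybenzaldehyde is assumed to be commercially available.

**Fragment A (steps 1–7)**

Step 1
Reactants: 1 1-(2,4,6-trihydroxyphenyl)ethan-1-one
Product: 2 1-[2,4-bis(benzyloxy)-6-hydroxyphenyl]ethan-1-one
Conditions: BnBr (2.1 equiv), K2CO3, DMF, rt
Reagents that add atoms: benzyl bromide, BrCc1ccccc1
Why: Williamson O-benzylation, in which the para hydroxyl and one ortho hydroxyl react while the last ortho hydroxyl stays locked in a hydrogen bond to the acetyl carbonyl and is left free.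

Step 2
Reactants: 2 1-[2,4-bis(benzyloxy)-6-hydroxyphenyl]ethan-1-one
Product: 3 1-[4,6-bis(benzyloxy)-2-hydroxy-3-iodophenyl]ethan-1-one
Conditions: NIS (1.05 equiv), CF3CO2H (cat.), MeCN, 0 °C to rt
Reagents that add atoms: N-iodosuccinimide, O=C1CCC(=O)N1I
Why: Electrophilic aromatic iodination, directed by the free chelated phenol to its ortho carbon, which is also less crowded than the carbon between the two benzyloxy groups.

Step 3
Reactants: 3 1-[4,6-bis(benzyloxy)-2-hydroxy-3-iodophenyl]ethan-1-one
Product: 4 1-[4,6-bis(benzyloxy)-3-iodo-2-(methoxymethoxy)phenyl]ethan-1-one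
Conditions: NaH (1.1 equiv), MOMCl, DMF, 0 °C to rt
Reagents that add atoms: chloromethyl methyl ether, COCCl
Why: Williamson-type MOM protection of the sodium phenoxide by the reactive α-chloro ether, which caps the oxygen next to iodine so that it cannot add to the alkyne of step 4 and later becomes the C5 oxygen.

Step 4
Reactants: 4 1-[4,6-bis(benzyloxy)-3-iodo-2-(methoxymethoxy)phenyl]ethan-1-one; 5 2-methylbut-3-yn-2-ol
Product: 6 1-[4,6-bis(benzyloxy)-3-(3-hydroxy-3-methylbut-1-yn-1-yl)-2-(methoxymethoxy)phenyl]ethan-1-one
Conditions: Pd(PPh3)2Cl2 (5 mol %), CuI (10 mol %), Et3N, DMF, 70 °C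
Reagents that add atoms: none
Why: Sonogashira coupling, in which the aryl iodide adds oxidatively to zerovalent palladium despite its two ortho alkoxy groups and the copper acetylide of the unprotected tertiary propargylic alcohol transmetalates.

Step 5
Reactants: 6 1-[4,6-bis(benzyloxy)-3-(3-hydroxy-3-methylbut-1-yn-1-yl)-2-(methoxymethoxy)phenyl]ethan-1-one
Product: 7 1-[4,6-dihydroxy-3-(3-hydroxy-3-methylbutyl)-2-(methoxymethoxy)phenyl]ethan-1-one
Conditions: H2 (1 atm), 10% Pd/C, EtOAc, rt
Reagents that add atoms: none
Why: Heterogeneous catalytic hydrogenation saturates the alkyne to the 3-hydroxy-3-methylbutyl chain and cleaves both benzyl ethers by hydrogenolysis in one operation, while the chelated aryl ketone, the MOM acetal and the non-benzylic tertiary alcohol should persist under neutral conditions.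

Step 6
Reactants: 7 1-[4,6-dihydroxy-3-(3-hydroxy-3-methylbutyl)-2-(methoxymethoxy)phenyl]ethan-1-one
Product: 8 1-[6-hydroxy-3-(3-hydroxy-3-methylbutyl)-2,4-bis(methoxymethoxy)phenyl]ethan-1-one
Conditions: MOMCl (1.05 equiv), K2CO3, acetone, 0 °C to rt
Reagents that add atoms: chloromethyl methyl ether, COCCl
Why: Selective Williamson-type MOM protection of the C4 hydroxyl, which is para to the acetyl group, more acidic and not hydrogen-bonded, so that the chelated C6 hydroxyl next to the ring C–H and the tertiary alcohol stay free.

Step 7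
Reactants: 8 1-[6-hydroxy-3-(3-hydroxy-3-methylbutyl)-2,4-bis(methoxymethoxy)phenyl]ethan-1-one
Product: 10 6-(3-hydroxy-3-methylbutyl)-3-iodo-5,7-bis(methoxymethoxy)-4H-chromen-4-one, via enaminone 9 (not isolated)
Conditions: Me2NCH(OMe)2, 90 °C; then I2, pyridine, CHCl3, rt
Reagents that add atoms: N,N-dimethylformamide dimethyl acetal, COC(OC)N(C)C; iodine, II
Why: Enaminone condensation of the methyl ketone followed by iodine-mediated cyclisation (the standard 3-iodochromone synthesis), in which the only free phenol adds to the iodinated enaminone and dimethylamine is lost, so ring C closes in one sense only.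

**Fragment B (steps 8–12)**

Step 8
Reactants: 11 5-bromo-2,4-dihydroxybenzaldehyde
Product: 12 5-bromo-2-hydroxy-4-(methoxymethoxy)benzaldehyde
Conditions: MOMCl (1.05 equiv), K2CO3, acetone, rt
Reagents that add atoms: chloromethyl methyl ether, COCCl
Why: Selective Williamson-type MOM protection of the C4 hydroxyl (para to the formyl group), the C2 hydroxyl being held in a hydrogen bond to the aldehyde.

Step 9
Reactants: 12 5-bromo-2-hydroxy-4-(methoxymethoxy)benzaldehyde
Product: 13 5-bromo-4-(methoxymethoxy)-2-(propan-2-yloxy)benzaldehyde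
Conditions: 2-bromopropane (3 equiv), K2CO3, DMF, 60 °C
Reagents that add atoms: 2-bromopropane, CC(C)Br
Why: Williamson ether synthesis with a secondary halide in excess, which installs the isopropyl ether whose methine carbon and two methyls are to become C2 and the gem-dimethyl group of ring D.

Step 10
Reactants: 13 5-bromo-4-(methoxymethoxy)-2-(propan-2-yloxy)benzaldehyde
Product: 14 1-bromo-5-ethynyl-2-(methoxymethoxy)-4-(propan-2-yloxy)benzene
Conditions: dimethyl (1-diazo-2-oxopropyl)phosphonate, K2CO3, MeOH, rt
Reagents that add atoms: dimethyl (1-diazo-2-oxopropyl)phosphonate, CC(=O)C(=[N+]=[N-])P(=O)(OC)OC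
Why: Seyferth–Gilbert homologation with the Ohira–Bestmann reagent, in which methanolysis frees the diazomethylphosphonate anion that olefinates the aldehyde, loses N2 and gives the terminal alkyne by a 1,2-hydrogen shift under conditions that spare the aryl bromide and the MOM ether.

Step 11
Reactants: 14 1-bromo-5-ethynyl-2-(methoxymethoxy)-4-(propan-2-yloxy)benzene
Product: 15 6-bromo-7-(methoxymethoxy)-2,2-dimethyl-2H-chromene
Conditions: [(XPhos)Au(NCMe)]SbF6 (5 mol %), 4 Å molecular sieves, ClCH2CH2Cl, 70 °C
Reagents that add atoms: none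
Why: Proposed new method: the cationic monovalent gold centre binds the terminal alkyne of 14 and slips toward the terminal carbon, so positive charge builds on the ring-bound alkyne carbon (ortho to the isopropoxy oxygen, para to the methoxymethoxy oxygen), and the isopropyl methine hydrogen, held 1,5 to that carbon, moves as hydride through a six-membered transition state to leave an aryl oxocarbenium ion (ArO+=CMe2) and a (Z)-2-arylvinylgold unit. The gold-bearing carbon (future C3) then attacks the oxocarbenium carbon (future C2) through its C–Au bond, the resulting benzylic cation at C4 is beta to gold and expels the gold cation to give the C3=C4 double bond, so the catalyst turns over and the step is a redox-neutral cycloisomerisation. The closest known reaction types are the Lewis-acid hydride-transfer cyclisation of ortho-vinylaryl alkyl ethers carrying acceptor alkenes to 3,4-dihydro-2H-chromenes (same 1,5 geometry, same C2–C3 closure) and the gold- or platinum-catalysed 1,5-hydride shift/cyclisation of alkyl ethers onto tethered unactivated terminal alkynes; joining an aryl isopropyl ether donor to an ortho ethynyl acceptor to reach a 2H-chromene directly is the untested element. Ring D closes at carbon and not at oxygen, in a 6-endo-trig mode on the oxocarbenium carbon with both the C=O+ unit and the C3=C4 unit ending inside the ring, and no stereocentre is formed. The step needs hydride delivery to the ring-bound alkyne carbon and six-ring closure at the gold-bearing carbon in preference to 5-endo addition of the ether oxygen to the alkyne or closure through C4 to a 3-methylene-2,3-dihydrobenzofuran: the ortho and para oxygens polarise the alkyne for Markovnikov hydride delivery and stabilise the C4 cation of the six-ring pathway, the tertiary C–H is the only hydridic C–H within reach (the methoxymethyl group is para and the bromine meta to the alkyne), the oxygen adduct of a simple alkyl ether can only revert, and molecular sieves keep water from trapping the oxocarbenium ion.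

Step 12
Reactants: 15 6-bromo-7-(methoxymethoxy)-2,2-dimethyl-2H-chromene
Product: 16 2-[7-(methoxymethoxy)-2,2-dimethyl-2H-chromen-6-yl]-4,4,5,5-tetramethyl-1,3,2-dioxaborolane
Conditions: B2pin2, Pd(dppf)Cl2 (5 mol %), KOAc, 1,4-dioxane, 90 °C
Reagents that add atoms: bis(pinacolato)diboron, CC1(C)OB(OC1(C)C)B1OC(C)(C)C(C)(C)O1
Why: Miyaura borylation, in which the aryl bromide adds oxidatively to zerovalent palladium and acetate-assisted transmetalation with the diboron reagent gives the pinacol boronate without touching the chromene double bond.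

**Union and deprotection (steps 13–14)**

Step 13
Reactants: 10 6-(3-hydroxy-3-methylbutyl)-3-iodo-5,7-bis(methoxymethoxy)-4H-chromen-4-one; 16 2-[7-(methoxymethoxy)-2,2-dimethyl-2H-chromen-6-yl]-4,4,5,5-tetramethyl-1,3,2-dioxaborolane
Product: 17 6-(3-hydroxy-3-methylbutyl)-5,7-bis(methoxymethoxy)-3-[7-(methoxymethoxy)-2,2-dimethyl-2H-chromen-6-yl]-4H-chromen-4-one
Conditions: Pd(dppf)Cl2 (5 mol %), K2CO3, 1,4-dioxane–H2O, 80 °C
Reagents that add atoms: none
Why: Suzuki–Miyaura coupling, in which the 3-iodochromone (a vinylogous acyl iodide) adds readily to zerovalent palladium and the electron-rich boronate transmetalates under carbonate, joining C3 of ring C to C1' of ring B with the free tertiary alcohol tolerated.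

Step 14
Reactants: 17 6-(3-hydroxy-3-methylbutyl)-5,7-bis(methoxymethoxy)-3-[7-(methoxymethoxy)-2,2-dimethyl-2H-chromen-6-yl]-4H-chromen-4-one
Product: 18 5,7-dihydroxy-6-(3-hydroxy-3-methylbutyl)-3-(7-hydroxy-2,2-dimethyl-2H-chromen-6-yl)-4H-chromen-4-one
Conditions: HCl (1 M) in MeOH–THF, 40 °C
Reagents that add atoms: none
Why: Acid-catalysed acetal solvolysis (MOM removal), in which each aryl MOM ether releases its phenol and the methoxymethyl cation is captured by methanol, while the 2,2-dimethylchromene and the non-activated tertiary alcohol should survive the dilute acid at mild temperature.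

**Compound list**

1 | 1-(2,4,6-trihydroxyphenyl)ethan-1-one | CC(=O)c1c(O)cc(O)cc1O | starting material
2 | 1-[2,4-bis(benzyloxy)-6-hydroxyphenyl]ethan-1-one | CC(=O)c1c(O)cc(OCc2ccccc2)cc1OCc1ccccc1 | intermediate
3 | 1-[4,6-bis(benzyloxy)-2-hydroxy-3-iodophenyl]ethan-1-one | CC(=O)c1c(O)c(I)c(OCc2ccccc2)cc1OCc1ccccc1 | intermediate
4 | 1-[4,6-bis(benzyloxy)-3-iodo-2-(methoxymethoxy)phenyl]ethan-1-one | CC(=O)c1c(OCOC)c(I)c(OCc2ccccc2)cc1OCc1ccccc1 | intermediate
5 | 2-methylbut-3-yn-2-ol | CC(C)(O)C#C | starting material
6 | 1-[4,6-bis(benzyloxy)-3-(3-hydroxy-3-methylbut-1-yn-1-yl)-2-(methoxymethoxy)phenyl]ethan-1-one | CC(=O)c1c(OCOC)c(C#CC(C)(C)O)c(OCc2ccccc2)cc1OCc1ccccc1 | intermediate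
7 | 1-[4,6-dihydroxy-3-(3-hydroxy-3-methylbutyl)-2-(methoxymethoxy)phenyl]ethan-1-one | CC(=O)c1c(OCOC)c(CCC(C)(C)O)c(O)cc1O | intermediate
8 | 1-[6-hydroxy-3-(3-hydroxy-3-methylbutyl)-2,4-bis(methoxymethoxy)phenyl]ethan-1-one | CC(=O)c1c(OCOC)c(CCC(C)(C)O)c(OCOC)cc1O | intermediate
9 | (E)-3-(dimethylamino)-1-[6-hydroxy-3-(3-hydroxy-3-methylbutyl)-2,4-bis(methoxymethoxy)phenyl]prop-2-en-1-one | CN(C)/C=C/C(=O)c1c(OCOC)c(CCC(C)(C)O)c(OCOC)cc1O | intermediate
10 | 6-(3-hydroxy-3-methylbutyl)-3-iodo-5,7-bis(methoxymethoxy)-4H-chromen-4-one | CC(C)(O)CCc1c(OCOC)cc2occ(I)c(=O)c2c1OCOC | intermediate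
11 | 5-bromo-2,4-dihydroxybenzaldehyde | O=Cc1cc(Br)c(O)cc1O | starting material
12 | 5-bromo-2-hydroxy-4-(methoxymethoxy)benzaldehyde | O=Cc1cc(Br)c(OCOC)cc1O | intermediate
13 | 5-bromo-4-(methoxymethoxy)-2-(propan-2-yloxy)benzaldehyde | O=Cc1cc(Br)c(OCOC)cc1OC(C)C | intermediate
14 | 1-bromo-5-ethynyl-2-(methoxymethoxy)-4-(propan-2-yloxy)benzene | C#Cc1cc(Br)c(OCOC)cc1OC(C)C | intermediate
15 | 6-bromo-7-(methoxymethoxy)-2,2-dimethyl-2H-chromene | COCOc1cc2OC(C)(C)C=Cc2cc1Br | intermediate
16 | 2-[7-(methoxymethoxy)-2,2-dimethyl-2H-chromen-6-yl]-4,4,5,5-tetramethyl-1,3,2-dioxaborolane | COCOc1cc2OC(C)(C)C=Cc2cc1B1OC(C)(C)C(C)(C)O1 | intermediate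
17 | 6-(3-hydroxy-3-methylbutyl)-5,7-bis(methoxymethoxy)-3-[7-(methoxymethoxy)-2,2-dimethyl-2H-chromen-6-yl]-4H-chromen-4-one | CC(C)(O)CCc1c(OCOC)cc2occ(-c3cc4C=CC(C)(C)Oc4cc3OCOC)c(=O)c2c1OCOC | intermediate
18 | 5,7-dihydroxy-6-(3-hydroxy-3-methylbutyl)-3-(7-hydroxy-2,2-dimethyl-2H-chromen-6-yl)-4H-chromen-4-one | CC(C)(O)CCc1c(O)cc2occ(-c3cc4c(cc3O)OC(C)(C)C=C4)c(=O)c2c1O | target

**Step count**

Total steps: 14. Longest linear sequence: 9 steps (steps 1–7, then 13 and 14); fragment B contributes 5 steps (8–12).

**Steps most likely to fail**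

1. Step 11 (proposed new method). Hydride transfer may be too slow, so that the ether oxygen adds to the activated alkyne with loss of the isopropyl group, the ring closes through the benzylic carbon to a five-membered ring, or the terminal alkyne is hydrated or oligomerised. The fallback uses known chemistry and closes ring D at oxygen. It sets out from 12: excess 2-methylprop-1-en-1-ylmagnesium bromide in THF at 0 °C adds to the aldehyde to give racemic 4-bromo-2-(1-hydroxy-3-methylbut-2-en-1-yl)-5-(methoxymethoxy)phenol F1. Warming F1 in toluene with a catalytic amount of pyridinium p-toluenesulfonate dehydrates it to the ortho-quinone methide, which closes by 6π oxa-electrocyclisation. The fallback comes back to the route at 15, so steps 9 to 11 are not needed.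

2. Step 13. Protodeboronation of the electron-rich ortho-alkoxy boronate and hydroxide-induced opening of the pyranone ring may outrun a slow transmetalation between two ortho-substituted partners. The fallback is an anhydrous, base-free Negishi coupling that sets out from 15. Bromine–lithium exchange (n-BuLi, THF, −78 °C) gives [7-(methoxymethoxy)-2,2-dimethyl-2H-chromen-6-yl]lithium F2. ZnCl2 converts it into chloro[7-(methoxymethoxy)-2,2-dimethyl-2H-chromen-6-yl]zinc F3, which is coupled with 10 (Pd(OAc)2, SPhos, THF, rt), where cross-coupling should outrun protonation by the tertiary hydroxyl. The fallback comes back to the route at 17; step 12 is then not needed.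

3. Step 14. Protic acid may ionise the tertiary alcohol (cyclisation onto the neighbouring C5 or C7 hydroxyl to a dihydropyran, or elimination) or promote addition to the chromene double bond before all three MOM groups are gone. The fallback replaces protic solvolysis by silyl exchange and sets out from 17. Me3SiOTf and 2,2'-bipyridyl in MeCN at 0 °C should convert the aryl MOM ethers into aryl trimethylsilyl ethers and silylate the tertiary alcohol, giving 3-[2,2-dimethyl-7-(trimethylsilyloxy)-2H-chromen-6-yl]-6-[3-methyl-3-(trimethylsilyloxy)butyl]-5,7-bis(trimethylsilyloxy)-4H-chromen-4-one F4. Brief treatment of F4 with K2CO3 in MeOH at 0 °C removes the silyl groups, and the fallback comes back to the route at 18.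

**Further compounds**

F1 | step 11 | 4-bromo-2-(1-hydroxy-3-methylbut-2-en-1-yl)-5-(methoxymethoxy)phenol (racemic) | CC(C)=CC(O)c1cc(Br)c(OCOC)cc1O
F2 | step 13 | [7-(methoxymethoxy)-2,2-dimethyl-2H-chromen-6-yl]lithium | [Li]c1cc2C=CC(C)(C)Oc2cc1OCOC
F3 | step 13 | chloro[7-(methoxymethoxy)-2,2-dimethyl-2H-chromen-6-yl]zinc | Cl[Zn]c1cc2C=CC(C)(C)Oc2cc1OCOC
F4 | step 14 | 3-[2,2-dimethyl-7-(trimethylsilyloxy)-2H-chromen-6-yl]-6-[3-methyl-3-(trimethylsilyloxy)butyl]-5,7-bis(trimethylsilyloxy)-4H-chromen-4-one | CC(C)(CCc1c(O[Si](C)(C)C)cc2occ(-c3cc4C=CC(C)(C)Oc4cc3O[Si](C)(C)C)c(=O)c2c1O[Si](C)(C)C)O[Si](C)(C)C
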